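Late in a flask charged with equal amounts of electrophile and nucleophile, a second-order step that uses the two one for one and keeps a fixed constant slows with the square of what is left, so the part of the electrophile left is one over one plus the turnovers.

all flasks: electrophile 24 mM
- north-east: nucleophile 1.5 equiv; free base 2 equiv; run made earlier
- cedar: nucleophile 1.00 equiv; free base 2.00 equiv; time 25 h
- elm: nucleophile 1.00 equiv; free base 2.60 equiv; time 25 h
- ash: nucleophile 1.00 equiv; free base 3.40 equiv; time 25 h

north-east run (percent of the electrophile charged)

| time / h | electrophile / % | target / % |
|---|---|---|
| 1.33 | 29.7 | 67.6 |
| 2.50 | 19.5 | 72.9 |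
| 4.00 | 13.0 | 72.8 |
| 8.00 | 5.0 | 64.0 |
| 15.0 | 0.7 | 50.3 |

(readings scatter by 0.3 percentage points)

1. part of the electrophile that has reacted at the end, cedar
2. part of the electrophile that has reacted at the end, elm
3. part of the electrophile that has reacted at the end, ash
4. what raising the equivalents of free base from its lowest to its highest value here does to the part of the electrophile that has reacted (changes below 5 percentage points count as none) (it falls / it rises / no change)

- on the list of suspects stand: electrophile + nucleophile -> acid set free + target; acid set free + target -> side product; acid set free + free base <-> salt of the base; nucleophile + acid set free <-> protonated nucleophile; free base <-> dormant form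
- no earlier run changes the charge of free base; that part of a forecast is a guess

Taking the nucleophile used as equal to the electrophile used, the north-east reading at 8.00 h gives a constant of 0.0208 mM⁻¹ h⁻¹, and the reading at 1.33 h gives 0.0364 mM⁻¹ h⁻¹. With the later constant, cedar counts 12.5 turnovers, a turnover count being constant times electrophile charged times time. That leaves 7.43%, so my estimate is 92.6% reacted. If more free base restored the earlier constant, which is a guess, the part left would drop by 3.1 percentage points, less than the 5 points that counts as a change.

The forecast gives 92.5% for cedar, 93.8% for elm and 95% for ash, with the trend no change: “More base frees more nucleophile, so conversion should creep up”.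

Cedar gives 92.0%, elm 92.3% and ash 92.7%, a change of 0.8 points, so the trend is no change and the forecast held. Read back from the electrophile left, cedar counts 11.4 turnovers and ash 12.8.

    electrophile + nucleophile → acid set free + target (k = 71.1 M⁻¹ h⁻¹)
    acid set free + target → side product (k = 28.8 M⁻¹ h⁻¹)
    acid set free + free base ⇌ salt of the base (K = 56.7 M⁻¹, k = 23.6 M⁻¹ h⁻¹)
    nucleophile + acid set free ⇌ protonated nucleophile, settled at all times (K = 1340 M⁻¹)
    free base ⇌ dormant form (K = 0.266, k = 0.0621 h⁻¹)

Cedar is not at rest at 25 h. Ten times the turnovers, 125, leave 0.794% of the electrophile, and cedar at 250 h holds 0.383%. By the same constant, a neighbour of cedar charged with 60 mM of electrophile reckons at 31.1 turnovers, which leave 3.11%, and it holds 3.9% at 25.0 h. Between 25.0 h and 250 h, the side product in cedar climbs from 65.9% to 97.2% while target falls from 26.1% to 2.46%.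

The data were generated by integration from invented constants; scatter was added.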